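(The readings are calculated on assumed constants; the scatter is artificial.)

A closed flask cannot hold its starting material at one concentration, so its ring share slides as it empties.

| flask | starting material | remark | time |
|---|---|---|---|
| zeta | 2 M | run made earlier |  |
| delta | 3 M | run made earlier |  |
| cedar | 2.0 M | a closed flask charged with all of it at once and left for 2.0 h | 2.0 h |
| oak | 2.0 M | a single well-mixed tank run continuously and read at steady state, 2.0 h in it on average |  |

- zeta (time / min: single ring / %): 10.0: 22; 20.0: 26; 30.0: 31; 60.0: 35; 120: 39
- delta (time / min: single ring / %): 8.00: 15; 15.0: 21; 20.0: 22; 30.0: 26; 40.0: 25

(scatter of a reading: 1.5 percentage points)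

- the set-up with the highest amount of single ring at the outlet or at the end, in percent of the starting material put in ("none" if the first two lie within 2 percentage points) (cedar / oak / none)
- amount of single ring at the outlet or at the end, in percent of the starting material put in, cedar
- amount of single ring at the outlet or at the end, in percent of the starting material put in, oak

- the stated concentrations are those of everything mixed, before any reaction; amounts are the same in each set-up
- what was read earlier has a scatter of 1.5 percentage points, one standard deviation
- the earlier runs were made in a closed, stirred flask

Compare the 20.0 min readings: the delta run gives 22% and the zeta run 26%, less ring from the stronger charge, so set a first-order closure against a second-order loss. Define c* as the concentration of starting material at which closure and loss each take half of what reacts, the point where the selectivity factor is even. At concentration A the ring share is then c*/(c*+A), and a closed flask emptied from charge C yields (c*/C)·ln((c*+C)/c*). Take the equal-share concentration c* = 0.500 M, chosen to give 40.2% against the 39% read at 120 min; that is my figure for cedar.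

For oak, read the closure constant k from the zeta curve: 0.0435 min⁻¹ at 10.0 min and 0.0241 min⁻¹ at 60.0 min. Put into the tank balance, these bracket oak: 49.3% from below, 60.4% from above.

The forecast gives 39.5% for cedar and 52% for oak, the oak figure inside that bracket, and names oak, since “the well-mixed tank holds starting material at a low steady level”.

The flask gives 37.1% for cedar and 56.7% for oak, so oak.

    starting material → decomposition product (k = 1.90 × 10⁻⁷ s⁻¹)
    starting material + open dimer → open trimer (k = 3.20 × 10⁻⁴ L mol⁻¹ s⁻¹)
    2 starting material → open dimer (k = 6.90 × 10⁻⁴ L mol⁻¹ s⁻¹)
    starting material → single ring (k = 6.40 × 10⁻⁴ s⁻¹)
    open dimer → ring dimer (k = 0.00120 s⁻¹)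

Oak holds starting material at 0.246 M, half of c*, so with 12.3% of the charge unreacted the share of single ring reckons to 58.8%. In cedar, taking away the loss of 2 starting material to open dimer raises single ring from 37.1% to 99.0%, so that loss is the main reason for what cedar falls short. At ten times the residence time of oak, the same balance gives 86.6% to 91.8%, and that tank gives 90.3% of single ring.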